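**Plan**

1. Locants: C1 = ring CH(CH3); C4 = ring CH carrying the chain; C4a/C8a = ring-fusion carbons (C8a next to C1); C6 = C–CO2H; C7/C8 = C–OH; C11 = chain CH on C4; C18 = its CH2O; C15 = CH(CH3); C16 = terminal CH2O.
2. Retrosynthesis: remove the acetates and isopropyl ethers, take CO2H off C6 (directed metalation), then cut C11–C18 (one-carbon boron homologation) and C4–C11 (1,2-metallate rearrangement) to reach a C4 boronic ester of a trans-1-methyltetralin and a C11–C16 carbamate.
3. The tetralin comes from (1R)-1-methyl-1,2-dihydronaphthalene, which is cut across ring B at C1–C2 and C4–C4a into a 1-arylethyl chloride and a propanal homoenolate equivalent (C2–C3–C4).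
4. Feature used: C1 is benzylic and flanked by the C8 oxygen, and C4a is the only free carbon ortho to C8a and lies para to the C7 oxygen, so a three-carbon unit with nucleophilic C2 and carbonyl C4 can bridge C1 and C4a.
5. Forward order: ring A is bought; ring B is closed in one flask (C1–C2 coupling, then Friedel–Crafts cyclodehydration at C4a); boron is put on C4; the chain is joined at C4–C11 and extended by C18; the arene is carboxylated last.
6. Stereochemistry: C1 from the ligand of the stereoconvergent coupling; C4 from anti-to-methyl hydroboration and stereoretentive migration; C11 from (+)-sparteine-directed lithiation; C15 from (2S)-3-bromo-2-methylpropan-1-ol.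

Key step: step 4

Assumption: the sense of induction of the chiral ligands named in steps 4 and 5 is assigned by analogy with simpler benzylic halides and vinylarenes; if a trial run shows the opposite sense, the enantiomeric ligand is the one to use.

**Route**

Step 1
Reactants: 1 2,3-dihydroxybenzaldehyde
Product: 2 2,3-di(propan-2-yloxy)benzaldehyde
Conditions: 2-bromopropane, K2CO3, DMF, 60 °C
Reagents that add atoms: 2-bromopropane CC(C)Br
Why: Williamson ether synthesis on both phenols should give isopropyl ethers that withstand acid and organolithiums, direct the later ortho metalation and are removable with BCl3.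

Step 2
Reactants: 2 2,3-di(propan-2-yloxy)benzaldehyde
Product: 3 rac-1-[2,3-di(propan-2-yloxy)phenyl]ethan-1-ol
Conditions: MeMgBr, THF, 0 °C, then H2O
Reagents that add atoms: methylmagnesium bromide C[Mg]Br
Why: Grignard 1,2-addition creates C1 with its methyl group; the centre is left racemic because step 4 is stereoconvergent.

Step 3
Reactants: 3 rac-1-[2,3-di(propan-2-yloxy)phenyl]ethan-1-ol
Product: 4 rac-1-(1-chloroethyl)-2,3-di(propan-2-yloxy)benzene
Conditions: SOCl2, CH2Cl2, 0 °C, used crude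
Reagents that add atoms: thionyl chloride O=S(Cl)Cl
Why: Deoxychlorination of the electron-rich benzylic alcohol through its chlorosulfite should give the secondary benzylic chloride needed as the coupling electrophile.

Step 4
Reactants: 4 rac-1-(1-chloroethyl)-2,3-di(propan-2-yloxy)benzene; 5 [2-(1,3-dioxolan-2-yl)ethyl]zinc bromide
Product: 8 (1R)-1-methyl-7,8-di(propan-2-yloxy)-1,2-dihydronaphthalene, via acetal 6 (not isolated), via aldehyde 7 (not isolated)
Conditions: NiBr2·diglyme (10 mol %), (S)-iPr-Pybox (13 mol %), DMA, 0 °C; then TsOH·H2O, wet toluene, 70 °C, same flask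
Reagents that add atoms: none
Why: A nickel/Pybox-catalysed stereoconvergent Negishi coupling joins the racemic benzylic chloride (C1, through a benzylic radical captured by the chiral nickel alkyl) to the zinc reagent, a polarity-reversed propanal homoenolate equivalent, so that C1–C2 forms and C1 is set as R by the ligand whatever the configuration of 4. Acid then unmasks aldehyde 7, and its protonated carbonyl is attacked by C4a, the only free ortho carbon and para to the C7 ether oxygen, in a 6-exo-trig Friedel–Crafts hydroxyalkylation that closes ring B. Loss of water through the para-alkoxybenzyl cation gives the C3=C4 styrene. The closest known reaction types are enantioconvergent Negishi couplings of secondary benzylic halides with functionalised alkylzinc halides and the acid cyclodehydration of 4-arylbutanals to 1,2-dihydronaphthalenes. The step needs ring closure at C4a only, which the substitution pattern enforces because the other ortho carbon (C8) carries oxygen. It also needs C1 to stay intact, which is expected because C1 is neither allylic to the new alkene nor ionisable under these conditions.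

Step 5
Reactants: 8 (1R)-1-methyl-7,8-di(propan-2-yloxy)-1,2-dihydronaphthalene
Product: 9 2-[(1R,4R)-4-methyl-5,6-di(propan-2-yloxy)-1,2,3,4-tetrahydronaphthalen-1-yl]-4,4,5,5-tetramethyl-1,3,2-dioxaborolane
Conditions: CuCl (3 mol %), NaOtBu, (S)-DTBM-SEGPHOS, HBpin, toluene, rt
Reagents that add atoms: pinacolborane CC1(C)OBOC1(C)C
Why: Copper-hydride-catalysed Markovnikov hydroboration of the styrenic C3=C4 bond should put copper, then boron, on benzylic C4 from the face opposite the pseudoaxial C1 methyl group, with the chiral bisphosphine reinforcing this, to give the trans boronic ester.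

Step 6
Reactants: 10 (2S)-3-bromo-2-methylpropan-1-ol
Product: 11 {[(2S)-3-bromo-2-methylpropyl]oxy}(tert-butyl)dimethylsilane
Conditions: TBSCl, imidazole, DMF, rt
Reagents that add atoms: tert-butyl(chloro)dimethylsilane CC(C)(C)[Si](C)(C)Cl
Why: Imidazole-promoted silylation protects the future C16 oxygen against the organometallic steps and leaves C15 untouched.

Step 7
Reactants: 11 {[(2S)-3-bromo-2-methylpropyl]oxy}(tert-butyl)dimethylsilane
Product: 12 tert-butyl(dimethyl){[(2R)-2-methylhex-5-en-1-yl]oxy}silane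
Conditions: allylmagnesium bromide, Li2CuCl4 (5 mol %), THF, 0 °C
Reagents that add atoms: allylmagnesium bromide C=CC[Mg]Br
Why: Copper-catalysed Grignard cross-coupling at the primary bromide adds C11–C13; C15 is not involved and only its descriptor changes.

Step 8
Reactants: 12 tert-butyl(dimethyl){[(2R)-2-methylhex-5-en-1-yl]oxy}silane
Product: 14 (5R)-6-{[tert-butyl(dimethyl)silyl]oxy}-5-methylhexan-1-ol, via alkylborane 13 (not isolated)
Conditions: 9-BBN, THF, rt; then NaOH, H2O2, 0 °C to rt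
Reagents that add atoms: hydrogen peroxide OO
Why: Anti-Markovnikov hydroboration with 9-BBN and oxidative work-up should place the hydroxyl on the terminal carbon C11.

Step 9
Reactants: 14 (5R)-6-{[tert-butyl(dimethyl)silyl]oxy}-5-methylhexan-1-ol
Product: 15 (5R)-6-{[tert-butyl(dimethyl)silyl]oxy}-5-methylhexyl N,N-di(propan-2-yl)carbamate
Conditions: iPr2NCOCl, Et3N, CH2Cl2, reflux
Reagents that add atoms: N,N-di(propan-2-yl)carbamoyl chloride CC(C)N(C(C)C)C(Cl)=O
Why: O-Carbamoylation installs the group that directs α-lithiation at C11 and later acts as the leaving group.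

Step 10
Reactants: 15 (5R)-6-{[tert-butyl(dimethyl)silyl]oxy}-5-methylhexyl N,N-di(propan-2-yl)carbamate; 9 2-[(1R,4R)-4-methyl-5,6-di(propan-2-yloxy)-1,2,3,4-tetrahydronaphthalen-1-yl]-4,4,5,5-tetramethyl-1,3,2-dioxaborolane
Product: 18 2-[(1S,5R)-6-{[tert-butyl(dimethyl)silyl]oxy}-5-methyl-1-[(1S,4R)-4-methyl-5,6-di(propan-2-yloxy)-1,2,3,4-tetrahydronaphthalen-1-yl]hexyl]-4,4,5,5-tetramethyl-1,3,2-dioxaborolane, via lithiated carbamate 16 (not isolated), via boronate complex 17 (not isolated)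
Conditions: 15, s-BuLi, (+)-sparteine, Et2O, −78 °C; then 9, −78 °C; then MgBr2·OEt2, reflux
Reagents that add atoms: none
Why: In this lithiation–borylation homologation, (+)-sparteine-directed removal of the pro-R hydrogen, borylation with retention and antiperiplanar 1,2-metallate rearrangement (C4 migrates with retention, the carbamate leaves with inversion) should form C4–C11 and set C11 under reagent control.

Step 11
Reactants: 18 2-[(1S,5R)-6-{[tert-butyl(dimethyl)silyl]oxy}-5-methyl-1-[(1S,4R)-4-methyl-5,6-di(propan-2-yloxy)-1,2,3,4-tetrahydronaphthalen-1-yl]hexyl]-4,4,5,5-tetramethyl-1,3,2-dioxaborolane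
Product: 20 (2S,6R)-7-{[tert-butyl(dimethyl)silyl]oxy}-6-methyl-2-[(1S,4R)-4-methyl-5,6-di(propan-2-yloxy)-1,2,3,4-tetrahydronaphthalen-1-yl]heptan-1-ol, via homologated boronic ester 19 (not isolated)
Conditions: BrCH2Cl, n-BuLi, THF, −78 °C to rt; then NaOH, H2O2, 0 °C
Reagents that add atoms: bromochloromethane ClCBr; hydrogen peroxide OO
Why: Matteson one-carbon homologation with (chloromethyl)lithium inserts C18 into the C11–B bond with retention, and alkaline peroxide oxidises the primary boronic ester to the alcohol without touching C11.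

Step 12
Reactants: 20 (2S,6R)-7-{[tert-butyl(dimethyl)silyl]oxy}-6-methyl-2-[(1S,4R)-4-methyl-5,6-di(propan-2-yloxy)-1,2,3,4-tetrahydronaphthalen-1-yl]heptan-1-ol
Product: 22 (5R,8S)-8-[(2S,6R)-7-{[tert-butyl(dimethyl)silyl]oxy}-1-hydroxy-6-methylheptan-2-yl]-5-methyl-3,4-di(propan-2-yloxy)-5,6,7,8-tetrahydronaphthalene-2-carboxylic acid, via aryllithium 21 (not isolated)
Conditions: s-BuLi (3 equiv), TMEDA, THF, −78 to −30 °C; CO2; dilute HCl
Reagents that add atoms: carbon dioxide O=C=O
Why: Directed ortho metalation should remove C6–H, the only ring hydrogen ortho to an ether oxygen, after the alcohol is deprotonated, and CO2 carboxylates the aryllithium.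

Step 13
Reactants: 22 (5R,8S)-8-[(2S,6R)-7-{[tert-butyl(dimethyl)silyl]oxy}-1-hydroxy-6-methylheptan-2-yl]-5-methyl-3,4-di(propan-2-yloxy)-5,6,7,8-tetrahydronaphthalene-2-carboxylic acid
Product: 23 (5R,8S)-8-[(2S,6R)-1,7-dihydroxy-6-methylheptan-2-yl]-5-methyl-3,4-di(propan-2-yloxy)-5,6,7,8-tetrahydronaphthalene-2-carboxylic acid
Conditions: TBAF, THF, rt; dilute HCl work-up
Reagents that add atoms: none
Why: Fluoride-induced desilylation frees the C16 hydroxyl; the ethers, the carboxyl group and all stereocentres are inert.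

Step 14
Reactants: 23 (5R,8S)-8-[(2S,6R)-1,7-dihydroxy-6-methylheptan-2-yl]-5-methyl-3,4-di(propan-2-yloxy)-5,6,7,8-tetrahydronaphthalene-2-carboxylic acid
Product: 24 (5R,8S)-8-[(2S,6R)-1,7-bis(acetyloxy)-6-methylheptan-2-yl]-5-methyl-3,4-di(propan-2-yloxy)-5,6,7,8-tetrahydronaphthalene-2-carboxylic acid
Conditions: Ac2O, pyridine, DMAP (cat.), CH2Cl2, rt; aqueous NaHCO3, then dilute HCl
Reagents that add atoms: acetic anhydride CC(=O)OC(C)=O
Why: DMAP-catalysed O-acylation should acetylate both primary alcohols, and the transient mixed anhydride at the carboxyl group is hydrolysed on aqueous work-up.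

Step 15
Reactants: 24 (5R,8S)-8-[(2S,6R)-1,7-bis(acetyloxy)-6-methylheptan-2-yl]-5-methyl-3,4-di(propan-2-yloxy)-5,6,7,8-tetrahydronaphthalene-2-carboxylic acid
Product: 25 (5R,8S)-8-[(2S,6R)-1,7-bis(acetyloxy)-6-methylheptan-2-yl]-3,4-dihydroxy-5-methyl-5,6,7,8-tetrahydronaphthalene-2-carboxylic acid
Conditions: BCl3, CH2Cl2, −78 to 0 °C; H2O
Reagents that add atoms: none
Why: Lewis-acid ether cleavage: BCl3 coordinates the aryl ether oxygens (helped at C7 by the neighbouring carboxyl) and releases 2-chloropropane at low temperature, where the primary acetates are expected to survive.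

**Compound list**

1 | 2,3-dihydroxybenzaldehyde | O=Cc1cccc(O)c1O | starting material
2 | 2,3-di(propan-2-yloxy)benzaldehyde | O=Cc1cccc(OC(C)C)c1OC(C)C | intermediate
3 | rac-1-[2,3-di(propan-2-yloxy)phenyl]ethan-1-ol | CC(O)c1cccc(OC(C)C)c1OC(C)C | intermediate
4 | rac-1-(1-chloroethyl)-2,3-di(propan-2-yloxy)benzene | CC(Cl)c1cccc(OC(C)C)c1OC(C)C | intermediate
5 | [2-(1,3-dioxolan-2-yl)ethyl]zinc bromide | Br[Zn]CCC1OCCO1 | starting material
6 | 2-[(3R)-3-[2,3-di(propan-2-yloxy)phenyl]butyl]-1,3-dioxolane | C[C@H](CCC1OCCO1)c1cccc(OC(C)C)c1OC(C)C | intermediate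
7 | (4R)-4-[2,3-di(propan-2-yloxy)phenyl]pentanal | C[C@H](CCC=O)c1cccc(OC(C)C)c1OC(C)C | intermediate
8 | (1R)-1-methyl-7,8-di(propan-2-yloxy)-1,2-dihydronaphthalene | C1=CC[C@@H](C)c2c1ccc(OC(C)C)c2OC(C)C | intermediate
9 | 2-[(1R,4R)-4-methyl-5,6-di(propan-2-yloxy)-1,2,3,4-tetrahydronaphthalen-1-yl]-4,4,5,5-tetramethyl-1,3,2-dioxaborolane | CC1(C)OB(OC1(C)C)[C@@H]1CC[C@@H](C)c2c1ccc(OC(C)C)c2OC(C)C | intermediate
10 | (2S)-3-bromo-2-methylpropan-1-ol | OC[C@H](C)CBr | starting material
11 | {[(2S)-3-bromo-2-methylpropyl]oxy}(tert-butyl)dimethylsilane | CC(C)(C)[Si](C)(C)OC[C@H](C)CBr | intermediate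
12 | tert-butyl(dimethyl){[(2R)-2-methylhex-5-en-1-yl]oxy}silane | CC(C)(C)[Si](C)(C)OC[C@H](C)CCC=C | intermediate
13 | 9-[(5R)-6-{[tert-butyl(dimethyl)silyl]oxy}-5-methylhexyl]-9-borabicyclo[3.3.1]nonane | CC(C)(C)[Si](C)(C)OC[C@H](C)CCCCB1C2CCCC1CCC2 | intermediate
14 | (5R)-6-{[tert-butyl(dimethyl)silyl]oxy}-5-methylhexan-1-ol | CC(C)(C)[Si](C)(C)OC[C@H](C)CCCCO | intermediate
15 | (5R)-6-{[tert-butyl(dimethyl)silyl]oxy}-5-methylhexyl N,N-di(propan-2-yl)carbamate | CC(C)(C)[Si](C)(C)OC[C@H](C)CCCCOC(=O)N(C(C)C)C(C)C | intermediate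
16 | (1R,5R)-6-{[tert-butyl(dimethyl)silyl]oxy}-1-lithio-5-methylhexyl N,N-di(propan-2-yl)carbamate (as its (+)-sparteine complex) | CC(C)(C)[Si](C)(C)OC[C@H](C)CCC[C@@H]([Li])OC(=O)N(C(C)C)C(C)C | intermediate
17 | lithium boronate complex of 9 and 16: boron carries pinacolato, the (1R,4R)-tetralinyl group of 9 and the (1R)-1-(carbamoyloxy)alkyl group of 16 | CC(C)(C)[Si](C)(C)OC[C@H](C)CCC[C@H](OC(=O)N(C(C)C)C(C)C)[B-]1(OC(C)(C)C(C)(C)O1)[C@@H]1CC[C@@H](C)c2c1ccc(OC(C)C)c2OC(C)C.[Li+] | intermediate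
18 | 2-[(1S,5R)-6-{[tert-butyl(dimethyl)silyl]oxy}-5-methyl-1-[(1S,4R)-4-methyl-5,6-di(propan-2-yloxy)-1,2,3,4-tetrahydronaphthalen-1-yl]hexyl]-4,4,5,5-tetramethyl-1,3,2-dioxaborolane | CC(C)(C)[Si](C)(C)OC[C@H](C)CCC[C@H](B1OC(C)(C)C(C)(C)O1)[C@@H]1CC[C@@H](C)c2c1ccc(OC(C)C)c2OC(C)C | intermediate
19 | 2-[(2S,6R)-7-{[tert-butyl(dimethyl)silyl]oxy}-6-methyl-2-[(1S,4R)-4-methyl-5,6-di(propan-2-yloxy)-1,2,3,4-tetrahydronaphthalen-1-yl]heptyl]-4,4,5,5-tetramethyl-1,3,2-dioxaborolane | CC(C)(C)[Si](C)(C)OC[C@H](C)CCC[C@H](CB1OC(C)(C)C(C)(C)O1)[C@@H]1CC[C@@H](C)c2c1ccc(OC(C)C)c2OC(C)C | intermediate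
20 | (2S,6R)-7-{[tert-butyl(dimethyl)silyl]oxy}-6-methyl-2-[(1S,4R)-4-methyl-5,6-di(propan-2-yloxy)-1,2,3,4-tetrahydronaphthalen-1-yl]heptan-1-ol | CC(C)(C)[Si](C)(C)OC[C@H](C)CCC[C@H](CO)[C@@H]1CC[C@@H](C)c2c1ccc(OC(C)C)c2OC(C)C | intermediate
21 | dilithio species of 20: lithium alkoxide at C18–O and aryllithium at C6 | CC(C)(C)[Si](C)(C)OC[C@H](C)CCC[C@H](CO[Li])[C@@H]1CC[C@@H](C)c2c1cc([Li])c(OC(C)C)c2OC(C)C | intermediate
22 | (5R,8S)-8-[(2S,6R)-7-{[tert-butyl(dimethyl)silyl]oxy}-1-hydroxy-6-methylheptan-2-yl]-5-methyl-3,4-di(propan-2-yloxy)-5,6,7,8-tetrahydronaphthalene-2-carboxylic acid | CC(C)(C)[Si](C)(C)OC[C@H](C)CCC[C@H](CO)[C@@H]1CC[C@@H](C)c2c1cc(C(=O)O)c(OC(C)C)c2OC(C)C | intermediate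
23 | (5R,8S)-8-[(2S,6R)-1,7-dihydroxy-6-methylheptan-2-yl]-5-methyl-3,4-di(propan-2-yloxy)-5,6,7,8-tetrahydronaphthalene-2-carboxylic acid | OC[C@H](C)CCC[C@H](CO)[C@@H]1CC[C@@H](C)c2c1cc(C(=O)O)c(OC(C)C)c2OC(C)C | intermediate
24 | (5R,8S)-8-[(2S,6R)-1,7-bis(acetyloxy)-6-methylheptan-2-yl]-5-methyl-3,4-di(propan-2-yloxy)-5,6,7,8-tetrahydronaphthalene-2-carboxylic acid | CC(=O)OC[C@H](C)CCC[C@H](COC(C)=O)[C@@H]1CC[C@@H](C)c2c1cc(C(=O)O)c(OC(C)C)c2OC(C)C | intermediate
25 | (5R,8S)-8-[(2S,6R)-1,7-bis(acetyloxy)-6-methylheptan-2-yl]-3,4-dihydroxy-5-methyl-5,6,7,8-tetrahydronaphthalene-2-carboxylic acid | CC(=O)OC[C@H](C)CCC[C@H](COC(C)=O)[C@@H]1CC[C@@H](C)c2c1cc(C(=O)O)c(O)c2O | target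

**Count and risks**

Total steps: 15. Longest linear sequence: 11 steps (1–5, then 10–15).

Step 4. The nickel-catalysed coupling of this hindered, electron-rich benzylic chloride may lose enantioselectivity or suffer β-hydride elimination, and the electron-rich styrene may oligomerise under acid. The fallback is stereospecific instead of stereoconvergent and sets out from 3. Oxidation with MnO2 should give 1-[2,3-di(propan-2-yloxy)phenyl]ethan-1-one F1. Corey–Bakshi–Shibata reduction ((S)-methyl oxazaborolidine, BH3·SMe2) should give (1R)-1-[2,3-di(propan-2-yloxy)phenyl]ethan-1-ol F2, and carbamoylation (iPr2NCOCl, Et3N) the carbamate (1R)-1-[2,3-di(propan-2-yloxy)phenyl]ethyl N,N-di(propan-2-yl)carbamate F3. Lithiation (s-BuLi, Et2O, −78 °C), borylation with 2-[2-(1,3-dioxolan-2-yl)ethyl]-4,4,5,5-tetramethyl-1,3,2-dioxaborolane and 1,2-metallate rearrangement (MgBr2, MeOH) should give the tertiary boronic ester 2-[(2R)-2-[2,3-di(propan-2-yloxy)phenyl]-4-(1,3-dioxolan-2-yl)butan-2-yl]-4,4,5,5-tetramethyl-1,3,2-dioxaborolane F4 with inversion at C1. Protodeboronation with TBAF·3H2O (retention) comes back to 6, now isolated, which is cyclised to 8 with TsOH as in step 4.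

Step 10. Formation of the boronate complex between the hindered secondary benzylic boronic ester and the diamine-bound carbenoid may be slow or reversible, with loss of conversion or of configurational purity at C11. The fallback moves boron onto an alkene and sets out from 14 and 9. Oxidation of 14 (Dess–Martin periodinane) should give (5R)-6-{[tert-butyl(dimethyl)silyl]oxy}-5-methylhexanal F5. Seyferth–Gilbert homologation with the Ohira–Bestmann reagent (K2CO3, MeOH) should give tert-butyl(dimethyl){[(2R)-2-methylhept-6-yn-1-yl]oxy}silane F6, and bromoboration–protonolysis (B-bromo-9-BBN, then AcOH) {[(2R)-6-bromo-2-methylhept-6-en-1-yl]oxy}(tert-butyl)dimethylsilane F7. Bromine–lithium exchange (t-BuLi), addition to 9 and Zweifel olefination (I2, NaOMe; retention at C4) should give tert-butyl(dimethyl){[(2R)-2-methyl-6-[(1S,4R)-4-methyl-5,6-di(propan-2-yloxy)-1,2,3,4-tetrahydronaphthalen-1-yl]hept-6-en-1-yl]oxy}silane F8. Copper-hydride-catalysed anti-Markovnikov hydroboration (CuCl, NaOtBu, DTBM-SEGPHOS, HBpin) then sets C11 under ligand and C4 control and comes back at 19, which is oxidised to 20 as in step 11.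

Step 15. The two primary acetates may be partly lost, or the flanked C8 ether incompletely cleaved, under BCl3. The fallback changes the order of events and sets out from 23. BCl3 applied before acylation should give (5R,8S)-8-[(2S,6R)-1,7-dihydroxy-6-methylheptan-2-yl]-3,4-dihydroxy-5-methyl-5,6,7,8-tetrahydronaphthalene-2-carboxylic acid F9. Peracetylation (Ac2O, pyridine, aqueous work-up) should give (5R,8S)-3,4-bis(acetyloxy)-8-[(2S,6R)-1,7-bis(acetyloxy)-6-methylheptan-2-yl]-5-methyl-5,6,7,8-tetrahydronaphthalene-2-carboxylic acid F10. Chemoselective aminolysis of the two aryl acetates with pyrrolidine (CH2Cl2, 0 °C) comes back at 25.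

Further compounds
F1 | step 4 | 1-[2,3-di(propan-2-yloxy)phenyl]ethan-1-one | CC(=O)c1cccc(OC(C)C)c1OC(C)C
F2 | step 4 | (1R)-1-[2,3-di(propan-2-yloxy)phenyl]ethan-1-ol | C[C@@H](O)c1cccc(OC(C)C)c1OC(C)C
F3 | step 4 | (1R)-1-[2,3-di(propan-2-yloxy)phenyl]ethyl N,N-di(propan-2-yl)carbamate | C[C@@H](OC(=O)N(C(C)C)C(C)C)c1cccc(OC(C)C)c1OC(C)C
F4 | step 4 | 2-[(2R)-2-[2,3-di(propan-2-yloxy)phenyl]-4-(1,3-dioxolan-2-yl)butan-2-yl]-4,4,5,5-tetramethyl-1,3,2-dioxaborolane | C[C@@](CCC1OCCO1)(B1OC(C)(C)C(C)(C)O1)c1cccc(OC(C)C)c1OC(C)C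
F5 | step 10 | (5R)-6-{[tert-butyl(dimethyl)silyl]oxy}-5-methylhexanal | CC(C)(C)[Si](C)(C)OC[C@H](C)CCCC=O
F6 | step 10 | tert-butyl(dimethyl){[(2R)-2-methylhept-6-yn-1-yl]oxy}silane | CC(C)(C)[Si](C)(C)OC[C@H](C)CCCC#C
F7 | step 10 | {[(2R)-6-bromo-2-methylhept-6-en-1-yl]oxy}(tert-butyl)dimethylsilane | CC(C)(C)[Si](C)(C)OC[C@H](C)CCCC(Br)=C
F8 | step 10 | tert-butyl(dimethyl){[(2R)-2-methyl-6-[(1S,4R)-4-methyl-5,6-di(propan-2-yloxy)-1,2,3,4-tetrahydronaphthalen-1-yl]hept-6-en-1-yl]oxy}silane | CC(C)(C)[Si](C)(C)OC[C@H](C)CCCC(=C)[C@@H]1CC[C@@H](C)c2c1ccc(OC(C)C)c2OC(C)C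
F9 | step 15 | (5R,8S)-8-[(2S,6R)-1,7-dihydroxy-6-methylheptan-2-yl]-3,4-dihydroxy-5-methyl-5,6,7,8-tetrahydronaphthalene-2-carboxylic acid | OC[C@H](C)CCC[C@H](CO)[C@@H]1CC[C@@H](C)c2c1cc(C(=O)O)c(O)c2O
F10 | step 15 | (5R,8S)-3,4-bis(acetyloxy)-8-[(2S,6R)-1,7-bis(acetyloxy)-6-methylheptan-2-yl]-5-methyl-5,6,7,8-tetrahydronaphthalene-2-carboxylic acid | CC(=O)OC[C@H](C)CCC[C@H](COC(C)=O)[C@@H]1CC[C@@H](C)c2c1cc(C(=O)O)c(OC(C)=O)c2OC(C)=O
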